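**Strategy**

Ring A (labdane numbering) is disconnected at C1–C2 and C4–C5, a formal [3+3] annulation onto ring B. The key step exploits two oxygenated positions of the target: the C7 oxygen of ring B, used as a ketone whose β-phenylthio enone makes C5 an addition–elimination acceptor, and C19 on C4, used as an ester that makes C4 a nucleophile. Quaternary C10 carries C1 as an aldehyde. A phosphonium ester C2–C3–C4(CH3)–C19 first olefinates C1 as its ylide and then, as its ester enolate, closes ring A at C5 in the same flask, creating the C4 quaternary centre. The precursor is a monocyclic cyclohexenone aldehyde from a Diels–Alder reaction of a geraniol-derived enal.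

Key step: step 6

Remarks: Atom labels C1–C20 follow labdane numbering throughout. Assumption: the (R,R)-salen cobalt catalyst in step 3 is taken to give the (1R,6S)-adduct; if the sense of induction is the opposite, the (S,S)-catalyst is used. Compounds 1, 5 and 10 are commercial.

**Route**

Step 1
Reactants: 1 geraniol
Product: 2 geranyl triisopropylsilyl ether
Conditions: TIPSCl, imidazole, DMF, rt
Reagents that add atoms: triisopropylsilyl chloride, CC(C)[Si](Cl)(C(C)C)C(C)C
Why: Silyl ether protection of the primary allylic alcohol gives a C15 group that should survive acid, strong base, dissolving metal and hydride and is removed last by fluoride.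

Step 2
Reactants: 2 geranyl triisopropylsilyl ether
Product: 4 (2E,6E)-2,6-dimethyl-8-(triisopropylsilyloxy)octa-2,6-dienal, via allylic alcohol 3 (not isolated)
Conditions: SeO2 (0.3 eq), t-BuOOH, salicylic acid (cat.), CH2Cl2, rt; filter; MnO2, CH2Cl2, rt
Reagents that add atoms: selenium dioxide, O=[Se]=O; tert-butyl hydroperoxide, CC(C)(C)OO
Why: Catalytic SeO2/TBHP allylic oxidation (ene reaction, then [2,3]-shift) should attack only the terminal alkene at its E-methyl group, because the 2,3-alkene is deactivated by the allylic oxygen, and MnO2 allylic oxidation converges the crude alcohol/aldehyde mixture on the E-enal.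

Step 3
Reactants: 4 (2E,6E)-2,6-dimethyl-8-(triisopropylsilyloxy)octa-2,6-dienal; 5 Rawal's diene, (E)-3-(tert-butyldimethylsilyloxy)-N,N-dimethylbuta-1,3-dien-1-amine
Product: 7 (1R,6S)-1-methyl-6-[(3E)-3-methyl-5-(triisopropylsilyloxy)pent-3-en-1-yl]-4-oxocyclohex-2-ene-1-carbaldehyde, via cycloadduct 6 (not isolated)
Conditions: 5 (1.5 eq), (R,R)-(salen)Co(III)SbF6 (5 mol%), 4 Å MS, CH2Cl2, −40 → −20 °C; then 1 N HCl, THF, 0 °C
Reagents that add atoms: none
Why: Catalytic enantioselective Diels–Alder reaction of an α-substituted enal with a 1-amino-3-siloxy diene should join the CH2 terminus of the diene to the β-carbon (C9) and the aminated terminus to the α-carbon (C10), so that the E geometry becomes the cis relation of the C10 methyl and the C9 side chain while the catalyst fixes the absolute configuration, and acid then unmasks the enone by enol ether hydrolysis and loss of dimethylamine.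

Step 4
Reactants: 7 (1R,6S)-1-methyl-6-[(3E)-3-methyl-5-(triisopropylsilyloxy)pent-3-en-1-yl]-4-oxocyclohex-2-ene-1-carbaldehyde
Product: 9 (1S,6S)-1-methyl-6-[(3E)-3-methyl-5-(triisopropylsilyloxy)pent-3-en-1-yl]-4-oxo-2-(phenylsulfanyl)cyclohex-2-ene-1-carbaldehyde, via sulfide ketone 8 (not isolated)
Conditions: PhSH (1.0 eq), Et3N (cat.), CH2Cl2, 0 °C; then NCS, CCl4, 0 °C; Et3N, rt
Reagents that add atoms: thiophenol, Sc1ccccc1
Why: Thia-Michael addition followed by NCS chlorination α to sulfur and loss of HCl (Pummerer-type oxidation of a β-thio ketone to a β-thio enone) should place a leaving group on C5, and the sulfur-bearing centre of 8 is destroyed again so its configuration does not matter.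

Step 5
Reactants: 10 methyl 4-bromo-2-methylbutanoate (racemic)
Product: 11 (4-methoxy-3-methyl-4-oxobutyl)triphenylphosphonium bromide (racemic)
Conditions: PPh3, MeCN, reflux
Reagents that add atoms: triphenylphosphine, c1ccc(cc1)P(c1ccccc1)c1ccccc1
Why: SN2 quaternisation of triphenylphosphine by the primary bromide gives the Wittig salt, and racemic material suffices because its stereocentre is enolised in step 6.

Step 6
Reactants: 9 (1S,6S)-1-methyl-6-[(3E)-3-methyl-5-(triisopropylsilyloxy)pent-3-en-1-yl]-4-oxo-2-(phenylsulfanyl)cyclohex-2-ene-1-carbaldehyde; 11 (4-methoxy-3-methyl-4-oxobutyl)triphenylphosphonium bromide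
Product: 14 methyl 7-oxo-15-(triisopropylsilyloxy)labda-1,5,13E-trien-19-oate (19-ester β, cis to the C20 methyl; 9α-H), via ylide 12 (not isolated), via Wittig alkene 13 (not isolated)
Conditions: 11 (1.3 eq), KHMDS (1.25 eq), THF, −78 °C; add 9, −78 → 0 °C; then KHMDS (2.5 eq), 18-crown-6, −78 → 0 °C; NH4Cl
Reagents that add atoms: none
Why: KHMDS converts 11 into the non-stabilised ylide 12, which olefinates the aldehyde C1 of 9 to the Z-alkene 13 (C1=C2), and a second charge of base forms the ester enolate at C4, which adds to C5 of the β-phenylthio enone and expels thiophenolate. The closest known reaction types are the salt-free Z-selective Wittig reaction and the conjugate addition–elimination of enolates to β-(arylthio)enones, run here in tandem as a formal [3+3] annulation. Ring A closes in a 6-exo-trig addition onto C5=C6 followed by E1cB loss of PhS−, which restores the Δ5-7-ketone, so no stereocentre arises at C5 and the ring fusion is set later. The new quaternary stereocentre C4 is controlled by the existing C10 centre: the Z-alkene tether delivers the enolate to the α-face of C5 (the face of C1, anti to the C20 methyl), and the bulky potassium enolate unit should point away from ring B while the small methyl sits under it, which after planarisation at C5 places the ester β, cis to C20. The step needs chemoselective attack of the ylide on the aldehyde over the deactivated vinylogous thioester carbonyl, Z geometry (only the Z-alkene can reach C5) and ester enolate formation in the presence of the more acidic C8 hydrogens. The last is secured because proton transfer through HN(SiMe3)2 is reversible whereas cyclisation is irreversible, and the open, crown-ether-separated enolate favours steric over chelate control.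

Step 7
Reactants: 14 methyl 7-oxo-15-(triisopropylsilyloxy)labda-1,5,13E-trien-19-oate
Product: 15 methyl 7-oxo-15-(triisopropylsilyloxy)labda-5,13E-dien-19-oate
Conditions: RhCl(PPh3)3 (10 mol%), H2 (3 atm), PhH, rt
Reagents that add atoms: none
Why: Homogeneous hydrogenation with Wilkinson's catalyst is very sensitive to substitution and should saturate only the cis-disubstituted C1=C2 bond, leaving the trisubstituted side-chain alkene and the hindered conjugated C5=C6 bond.

Step 8
Reactants: 15 methyl 7-oxo-15-(triisopropylsilyloxy)labda-5,13E-dien-19-oate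
Product: 16 methyl 17-(dimethylamino)-7-oxo-15-(triisopropylsilyloxy)labda-5,13E-dien-19-oate (8β-H)
Conditions: LDA, THF, −78 °C; CH2=NMe2+ I−, −78 → 0 °C
Reagents that add atoms: Eschenmoser's salt (N,N-dimethylmethyleneiminium iodide), C[N+](C)=C.[I-]
Why: Kinetic α′-deprotonation of the enone can only occur at C8 (the γ-carbons C4 and C10 are quaternary), and the Mannich reaction with Eschenmoser's salt should install C17 there as a masked exocyclic methylene, trans to the C9 side chain.

Step 9
Reactants: 16 methyl 17-(dimethylamino)-7-oxo-15-(triisopropylsilyloxy)labda-5,13E-dien-19-oate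
Product: 18 17-(dimethylamino)-19-hydroxy-15-(triisopropylsilyloxy)labd-13E-en-7-one (5α-H, 8β-H), via lithium enolate 17 (not isolated)
Conditions: Li, NH3(l), THF, t-BuOH (1 eq), −78 °C; isoprene; evaporate NH3; LiAlH4, THF, 0 °C → rt; Rochelle salt
Reagents that add atoms: none
Why: Dissolving-metal (Birch-type) conjugate reduction should protonate C5 axially from the α-face to give the trans-decalin, and the lithium enolate formed protects the C7 ketone in situ while LiAlH4 reduces the hindered axial ester to the C19 alcohol.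

Step 10
Reactants: 18 17-(dimethylamino)-19-hydroxy-15-(triisopropylsilyloxy)labd-13E-en-7-one
Product: 19 19-acetoxy-17-(dimethylamino)-15-(triisopropylsilyloxy)labd-13E-en-7-one
Conditions: Ac2O, pyridine, DMAP (cat.), CH2Cl2, rt
Reagents that add atoms: acetic anhydride, CC(=O)OC(C)=O
Why: DMAP-catalysed acylation of the only free hydroxyl group fixes the C19 acetate before any other OH exists, so no selective acetylation is needed later.

Step 11
Reactants: 19 19-acetoxy-17-(dimethylamino)-15-(triisopropylsilyloxy)labd-13E-en-7-one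
Product: 20 19-acetoxy-17-(dimethylamino)-15-(triisopropylsilyloxy)labd-13E-en-7α-ol
Conditions: L-Selectride, THF, −78 °C; NH4Cl
Reagents that add atoms: none
Why: Bulky-hydride ketone reduction with L-Selectride should occur by equatorial attack from the β-face to give the axial 7α-alcohol, while the hindered neopentyl acetate survives at −78 °C.

Step 12
Reactants: 20 19-acetoxy-17-(dimethylamino)-15-(triisopropylsilyloxy)labd-13E-en-7α-ol
Product: 22 19-acetoxy-15-(triisopropylsilyloxy)labda-8(17),13E-dien-7α-ol, via amine oxide 21 (not isolated)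
Conditions: mCPBA (1.0 eq), K2CO3, CH2Cl2, −20 °C; basic alumina; then THF, 65 °C
Reagents that add atoms: none
Why: N-oxidation of the tertiary amine, which is much faster than alkene epoxidation, followed by thermal Cope elimination through a syn five-membered transition state can only remove the C8 hydrogen and should unveil the 8(17)-methylene next to the 7α-OH.

Step 13
Reactants: 22 19-acetoxy-15-(triisopropylsilyloxy)labda-8(17),13E-dien-7α-ol
Product: 23 19-acetoxylabda-8(17),13E-diene-7α,15-diol (target)
Conditions: TBAF, AcOH, THF, 0 °C → rt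
Reagents that add atoms: none
Why: Fluoride-mediated desilylation, buffered with acetic acid to prevent acetate hydrolysis or migration, should free the C15 allylic alcohol and give the target.

**Compound list**

1 | geraniol, (2E)-3,7-dimethylocta-2,6-dien-1-ol | CC(C)=CCC/C(C)=C/CO | starting material
2 | geranyl triisopropylsilyl ether | CC(C)=CCC/C(C)=C/CO[Si](C(C)C)(C(C)C)C(C)C | intermediate
3 | (2E,6E)-2,6-dimethyl-8-(triisopropylsilyloxy)octa-2,6-dien-1-ol | OC/C(C)=C/CC/C(C)=C/CO[Si](C(C)C)(C(C)C)C(C)C | intermediate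
4 | (2E,6E)-2,6-dimethyl-8-(triisopropylsilyloxy)octa-2,6-dienal | O=C/C(C)=C/CC/C(C)=C/CO[Si](C(C)C)(C(C)C)C(C)C | intermediate
5 | Rawal's diene, (E)-3-(tert-butyldimethylsilyloxy)-N,N-dimethylbuta-1,3-dien-1-amine | CN(C)/C=C/C(=C)O[Si](C)(C)C(C)(C)C | starting material
6 | (1R,2S,6S)-4-(tert-butyldimethylsilyloxy)-2-(dimethylamino)-1-methyl-6-[(3E)-3-methyl-5-(triisopropylsilyloxy)pent-3-en-1-yl]cyclohex-3-ene-1-carbaldehyde (amino cis to formyl) | CC(C)(C)[Si](C)(C)OC1=C[C@H](N(C)C)[C@](C)(C=O)[C@@H](CC/C(C)=C/CO[Si](C(C)C)(C(C)C)C(C)C)C1 | intermediate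
7 | (1R,6S)-1-methyl-6-[(3E)-3-methyl-5-(triisopropylsilyloxy)pent-3-en-1-yl]-4-oxocyclohex-2-ene-1-carbaldehyde | O=C1C=C[C@](C)(C=O)[C@@H](CC/C(C)=C/CO[Si](C(C)C)(C(C)C)C(C)C)C1 | intermediate
8 | (1S,6S)-1-methyl-6-[(3E)-3-methyl-5-(triisopropylsilyloxy)pent-3-en-1-yl]-4-oxo-2-(phenylsulfanyl)cyclohexane-1-carbaldehyde (mixture at C2) | O=C1CC(Sc2ccccc2)[C@](C)(C=O)[C@@H](CC/C(C)=C/CO[Si](C(C)C)(C(C)C)C(C)C)C1 | intermediate
9 | (1S,6S)-1-methyl-6-[(3E)-3-methyl-5-(triisopropylsilyloxy)pent-3-en-1-yl]-4-oxo-2-(phenylsulfanyl)cyclohex-2-ene-1-carbaldehyde | O=C1C=C(Sc2ccccc2)[C@](C)(C=O)[C@@H](CC/C(C)=C/CO[Si](C(C)C)(C(C)C)C(C)C)C1 | intermediate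
10 | methyl 4-bromo-2-methylbutanoate (racemic) | COC(=O)C(C)CCBr | starting material
11 | (4-methoxy-3-methyl-4-oxobutyl)triphenylphosphonium bromide (racemic) | COC(=O)C(C)CC[P+](c1ccccc1)(c1ccccc1)c1ccccc1.[Br-] | intermediate
12 | methyl 2-methyl-4-(triphenylphosphoranylidene)butanoate | COC(=O)C(C)CC=P(c1ccccc1)(c1ccccc1)c1ccccc1 | intermediate
13 | methyl (4Z)-2-methyl-5-[(1S,6S)-1-methyl-6-[(3E)-3-methyl-5-(triisopropylsilyloxy)pent-3-en-1-yl]-4-oxo-2-(phenylsulfanyl)cyclohex-2-en-1-yl]pent-4-enoate (mixture at C2 of the ester chain) | O=C1C=C(Sc2ccccc2)[C@](C)(/C=C\CC(C)C(=O)OC)[C@@H](CC/C(C)=C/CO[Si](C(C)C)(C(C)C)C(C)C)C1 | intermediate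
14 | methyl 7-oxo-15-(triisopropylsilyloxy)labda-1,5,13E-trien-19-oate (19-CO2Me β, 18-CH3 α, 20-CH3 β, 9α-H) | O=C1C=C2[C@@](C)(C(=O)OC)CC=C[C@]2(C)[C@@H](CC/C(C)=C/CO[Si](C(C)C)(C(C)C)C(C)C)C1 | intermediate
15 | methyl 7-oxo-15-(triisopropylsilyloxy)labda-5,13E-dien-19-oate | O=C1C=C2[C@@](C)(C(=O)OC)CCC[C@]2(C)[C@@H](CC/C(C)=C/CO[Si](C(C)C)(C(C)C)C(C)C)C1 | intermediate
16 | methyl 17-(dimethylamino)-7-oxo-15-(triisopropylsilyloxy)labda-5,13E-dien-19-oate (8β-H) | O=C1C=C2[C@@](C)(C(=O)OC)CCC[C@]2(C)[C@@H](CC/C(C)=C/CO[Si](C(C)C)(C(C)C)C(C)C)[C@@H]1CN(C)C | intermediate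
17 | lithium 6-en-7-olate of methyl 17-(dimethylamino)-7-oxo-15-(triisopropylsilyloxy)labd-13E-en-19-oate (5α-H) | [Li]OC1=C[C@H]2[C@@](C)(C(=O)OC)CCC[C@]2(C)[C@@H](CC/C(C)=C/CO[Si](C(C)C)(C(C)C)C(C)C)[C@@H]1CN(C)C | intermediate
18 | 17-(dimethylamino)-19-hydroxy-15-(triisopropylsilyloxy)labd-13E-en-7-one (5α-H, 8β-H) | O=C1C[C@H]2[C@@](C)(CO)CCC[C@]2(C)[C@@H](CC/C(C)=C/CO[Si](C(C)C)(C(C)C)C(C)C)[C@@H]1CN(C)C | intermediate
19 | 19-acetoxy-17-(dimethylamino)-15-(triisopropylsilyloxy)labd-13E-en-7-one | O=C1C[C@H]2[C@@](C)(COC(C)=O)CCC[C@]2(C)[C@@H](CC/C(C)=C/CO[Si](C(C)C)(C(C)C)C(C)C)[C@@H]1CN(C)C | intermediate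
20 | 19-acetoxy-17-(dimethylamino)-15-(triisopropylsilyloxy)labd-13E-en-7α-ol | CN(C)C[C@@H]1[C@H](O)C[C@H]2[C@@](C)(COC(C)=O)CCC[C@]2(C)[C@H]1CC/C(C)=C/CO[Si](C(C)C)(C(C)C)C(C)C | intermediate
21 | N-oxide of 20 | C[N+](C)([O-])C[C@@H]1[C@H](O)C[C@H]2[C@@](C)(COC(C)=O)CCC[C@]2(C)[C@H]1CC/C(C)=C/CO[Si](C(C)C)(C(C)C)C(C)C | intermediate
22 | 19-acetoxy-15-(triisopropylsilyloxy)labda-8(17),13E-dien-7α-ol | C=C1[C@H](O)C[C@H]2[C@@](C)(COC(C)=O)CCC[C@]2(C)[C@H]1CC/C(C)=C/CO[Si](C(C)C)(C(C)C)C(C)C | intermediate
23 | 19-acetoxylabda-8(17),13E-diene-7α,15-diol (CNP0209062.1) | C=C1[C@H](O)C[C@H]2[C@@](C)(COC(C)=O)CCC[C@]2(C)[C@H]1CC/C(C)=C/CO | target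

**Totals**

Total step count: 13. Longest linear sequence: 12 steps (steps 1–4 and 6–13; step 5 prepares the side-arm reagent).

**Steps most likely to fail, with fallbacks**

Step 6 (key step). What may go wrong is that enolisation at C8 outruns formation of the ester enolate so that ring closure stalls, or that the enolate attacks with poor facial selectivity at C4. The fallback keeps the ketone masked during the anionic ring closure, so that the ester is the only C–H acid. It sets out from cycloadduct 6, taken crude from the Diels–Alder reaction before the acid treatment, and ylide 12. Wittig olefination of the aldehyde of 6 should give the Z-alkene amino silyl enol ether F1. N-Methylation with MeOTf gives the allylic trimethylammonium triflate F2. KHMDS then forms the ester enolate, which should displace trimethylamine at C5 in an intramolecular allylic alkylation to give the bicyclic silyl enol ether F3; its C5 configuration is of no consequence. Saegusa–Ito oxidation of F3 with Pd(OAc)2 in MeCN re-forms the C5=C6 enone and returns to the route at 14.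

Step 3. What may go wrong is low reactivity of the β-substituted α-methyl enal, erosion of enantioselectivity, or competing hetero-Diels–Alder addition at the aldehyde. The fallback sets out from enal 4. A cationic oxazaborolidine-catalysed Diels–Alder reaction with 2-(triisopropylsilyloxy)buta-1,3-diene (made from methyl vinyl ketone) should give, with the usual para regiochemistry, the silyl enol ether aldehyde F4. Saegusa–Ito oxidation with Pd(OAc)2, whose β-hydride elimination can only involve C5, introduces the C5=C6 bond and returns to the route at 7.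

Step 9. What may go wrong is loss of the enolate protection, so that the ketone is over-reduced, or reductive damage to the ester or the Mannich base in the dissolving-metal stage. The fallback sets out from 16 and separates the reductions. Copper hydride conjugate reduction (Stryker's reagent or a phosphine-ligated CuH with a silane, then hydrolysis) delivers hydride to the α-face of C5 and should give the trans-fused keto ester F5. L-Selectride then gives the 7α-hydroxy ester F6, and LiAlH4 gives the 7α,19-diol F7. Acetylation with Ac2O/pyridine at 0 °C, selective for the primary C19 hydroxyl over the axial secondary one, returns to the route at 20.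

**Further compounds**

F1 | step 6 | methyl (4Z)-5-[(1S,2S,6S)-4-(tert-butyldimethylsilyloxy)-2-(dimethylamino)-1-methyl-6-[(3E)-3-methyl-5-(triisopropylsilyloxy)pent-3-en-1-yl]cyclohex-3-en-1-yl]-2-methylpent-4-enoate | CC(C)(C)[Si](C)(C)OC1=C[C@H](N(C)C)[C@](C)(/C=C\CC(C)C(=O)OC)[C@@H](CC/C(C)=C/CO[Si](C(C)C)(C(C)C)C(C)C)C1
F2 | step 6 | N-methyl trimethylammonium triflate of F1 | CC(C)(C)[Si](C)(C)OC1=C[C@H]([N+](C)(C)C)[C@](C)(/C=C\CC(C)C(=O)OC)[C@@H](CC/C(C)=C/CO[Si](C(C)C)(C(C)C)C(C)C)C1.[O-]S(=O)(=O)C(F)(F)F
F3 | step 6 | methyl 7-(tert-butyldimethylsilyloxy)-15-(triisopropylsilyloxy)labda-1,6,13E-trien-19-oate (C5 epimers) | CC(C)(C)[Si](C)(C)OC1=CC2[C@@](C)(C(=O)OC)CC=C[C@]2(C)[C@@H](CC/C(C)=C/CO[Si](C(C)C)(C(C)C)C(C)C)C1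
F4 | step 3 | (1S,6S)-1-methyl-6-[(3E)-3-methyl-5-(triisopropylsilyloxy)pent-3-en-1-yl]-4-(triisopropylsilyloxy)cyclohex-3-ene-1-carbaldehyde | O=C[C@@]1(C)CC=C(O[Si](C(C)C)(C(C)C)C(C)C)C[C@@H]1CC/C(C)=C/CO[Si](C(C)C)(C(C)C)C(C)C
F5 | step 9 | methyl 17-(dimethylamino)-7-oxo-15-(triisopropylsilyloxy)labd-13E-en-19-oate (5α-H, 8β-H) | O=C1C[C@H]2[C@@](C)(C(=O)OC)CCC[C@]2(C)[C@@H](CC/C(C)=C/CO[Si](C(C)C)(C(C)C)C(C)C)[C@@H]1CN(C)C
F6 | step 9 | methyl 17-(dimethylamino)-7α-hydroxy-15-(triisopropylsilyloxy)labd-13E-en-19-oate | CN(C)C[C@@H]1[C@H](O)C[C@H]2[C@@](C)(C(=O)OC)CCC[C@]2(C)[C@H]1CC/C(C)=C/CO[Si](C(C)C)(C(C)C)C(C)C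
F7 | step 9 | 17-(dimethylamino)-15-(triisopropylsilyloxy)labd-13E-ene-7α,19-diol | CN(C)C[C@@H]1[C@H](O)C[C@H]2[C@@](C)(CO)CCC[C@]2(C)[C@H]1CC/C(C)=C/CO[Si](C(C)C)(C(C)C)C(C)C
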